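The numbers of this flask are made up, and the outcome is calculated.

You are asked how much target stands after 15 min as the protic impurity in the charge goes from 2.50 mM to 20.0 mM. The scale has a natural zero: a flat row, with the four flasks alike.

| flask | solid substrate | gas phase | protic impurity | time |
|---|---|---|---|---|
| dusk | 0.050 M | 18 mM (held) | 2.50 mM | 15 min |
| noon | 0.050 M | 18 mM (held) | 5.00 mM | 15 min |
| spring | 0.050 M | 18 mM (held) | 10.0 mM | 15 min |
| midnight | 0.050 M | 18 mM (held) | 20.0 mM | 15 min |

    gas phase ⇌ dissolved gas, rate k1*(csat - [dissolved gas]) (k1 = 0.0061 /s, csat = 18 mM)
    2 dissolved gas → self-condensation product (k2 = 0.10 /M/s)
    dissolved gas + protic impurity → quenched reagent (k3 = 0.38 /M/s)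
    dissolved gas + target → over-reacted product (k4 = 0.018 /M/s)
    starting material + dissolved gas → target (k5 = 0.19 /M/s)
    solid substrate ⇌ starting material, rate k6*(cs6 - [starting material]) while solid is left; crystals form when [starting material] > cs6 (cs6 = 24 mM, k6 = 6.3 × 10⁻⁴ /s)

- where a step has two of a species, its rate is k times that concentration squared, and two are used at each turn
- solid, in amounts per volume of the solution: solid substrate
- at the start none of the gas is dissolved
- at the start none of the solid substrate is in solution
- "hardly changes" means that all values lie within two and a half points (for a concentration: within two and a half percent of the largest)
- run time (dusk): 15 min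

- amount of target at the end, in percent of the solid substrate charged for dusk, noon, spring, midnight, in this order
- how that number moves from the first to the last of them (falls all the way / hardly changes / rises all the way / rises, then falls / falls, then rises)

First, how much substrate can reach the solution? The solid dissolves fastest while c(starting material) is zero, at k6 times cs6, which is 0.0151 mM/s. Over the whole run that speed carries 27.2 % of the charge into solution, and this share is the feed ceiling. The protic impurity has no place in that product, so the ceiling stays at the zero of the scale.

Then can the impurity starve the gas instead? Gas enters fastest at k1 times csat, which over the run comes to 98.8 mM. The midnight charge of 20.0 mM is smaller than that, only 20.2 % of it, so I expect the impurity to delay the gas rather than starve it.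

So what part of the feed becomes target? Leaving the substrate aside, c(dissolved gas) steadies where transfer, k1 times (csat − c), matches self-condensation, which takes two of the dissolved gas at each turn of a step running at k2 times c squared, and that gives 12.7 mM. The step to target is then pseudo-first-order, and the run lasts 2.17 of its lifetimes; call that number x. A steady feed at the ceiling would then put ceiling × (1 − (1 − e^−x)/x) into target, which is 16.1 %. I take this as an estimate from above: the gas starts from nothing, and the feed slows as c(starting material) climbs. My commitment is a flat row somewhat under it.

The forecast gives 12.2 %, 12.1 %, 11.9 % and 11.5 %, shape: hardly changes, on the grounds that “The impurity only holds the gas down early, until it is used up”.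

The simulation gives 12.5 %, 12.4 %, 12.1 % and 11.6 %, shape: hardly changes, and the dusk value is lower than my estimate from above.

So watch the solid. At dusk 76.7 % of the charge is still solid at 15.0 min, so 23.3 % has entered against the feed ceiling of 27.2 %, and at midnight 22.9 % has entered against the same ceiling. That low solubility is the main reason the row stays flat. With it taken away, target reaches 66.1 % at dusk and 60.4 % at midnight, and the shape of the row turns, with a gap of 5.7 percentage points.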